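**Plan**

- Retrosynthesis: first cut the C8–CH(Ph) bond together with the acid (an enol-lactone annulation in reverse), then the side-chain CH=CMe2 bond back to CH2OH, then the two ring A bonds C7–C8 and C5–C6. This leaves a 3-prenyl δ-lactone and a 6-methyl-dihydropyranone-5-carbonyl chloride.
- Enabling feature: C6, the quaternary carbon of ring A (the carbocycle), lies between the C5 and C7 carbonyls and is 1,3 to the side-chain methine. C7, C6 and that methine are therefore C2, C3 and C5 of a δ-lactone whose ring oxygen is the future CH2OH, and C8 is the methyl group on C6 of the pyranone (ring B).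
- Forward order: ring B is made first (dihydropyranone from a δ-hydroxy-β-keto ester) and the δ-lactone in parallel. Ring A is then closed in one flask by enolate C-acylation and Claisen closure with lactone opening. Oxidation/Wittig and a carbene-catalysed annulation/hydrolysis complete the two side chains.
- Stereochemistry: C2/C3 of ring B come from ethyl (S)-3-hydroxybutanoate and an anti-selective Fráter–Seebach methylation. The side-chain methine comes from an oxazolidinone-controlled Michael addition, C6 from acylation trans to the C5 substituent of the lactone enolate, and the benzylic carbon from a chiral triazolium catalyst.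

Key step: step 11

Remark on numbering and tautomers: the bicyclic core is numbered as a chromene (O1, C2–C4 and C4a/C8a in ring B; C5–C8 in ring A), and the enolised trione is drawn as the C4 enol, other enol forms being the same compound.

Remark on the catalyst of step 14: both antipodes of the aminoindanol-derived triazolium salt are commercial, and its known sense of induction with cyclic 1,3-dicarbonyl nucleophiles is assumed to carry over, so the antipode that gives the (R) benzylic carbon is the one used.

**Route**

Step 1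
Reactants: 1 5-methylhex-5-enoic acid; 2 (S)-4-benzyloxazolidin-2-one
Product: 4 (S)-4-benzyl-3-(5-methylhex-5-enoyl)oxazolidin-2-one, via mixed pivalic anhydride 3 (not isolated)
Conditions: PivCl, Et3N, THF, −20 °C; then 2, LiCl, −20 °C → rt
Reagents that add atoms: (S)-4-benzyloxazolidin-2-one (2), O=C1N[C@@H](Cc2ccccc2)CO1
Why: Mixed-anhydride N-acylation of the oxazolidinone (LiCl-assisted acyl transfer) is the standard mild entry to such imides and should leave the 1,1-disubstituted alkene untouched.

Step 2
Reactants: 4 (S)-4-benzyl-3-(5-methylhex-5-enoyl)oxazolidin-2-one; 5 tert-butyl acrylate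
Product: 6 tert-butyl (4R)-4-{[(4S)-4-benzyl-2-oxooxazolidin-3-yl]carbonyl}-7-methyloct-7-enoate
Conditions: TiCl3(OiPr), iPr2NEt, CH2Cl2, 0 °C; then 5, 0 °C
Reagents that add atoms: tert-butyl acrylate (5), C=CC(=O)OC(C)(C)C
Why: In this titanium-enolate Michael addition of an Evans imide the chelated Z-enolate should add to the acrylate on the face opposite the benzyl group, which sets the (R) methine that becomes C5 of the lactone, the amine-buffered medium sparing the alkene.

Step 3
Reactants: 6 tert-butyl (4R)-4-{[(4S)-4-benzyl-2-oxooxazolidin-3-yl]carbonyl}-7-methyloct-7-enoate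
Product: 7 tert-butyl (4R)-4-(hydroxymethyl)-7-methyloct-7-enoate
Conditions: LiBH4, MeOH (1 equiv), Et2O, 0 °C
Reagents that add atoms: none
Why: Reductive cleavage of the imide by LiBH4 should be much faster than reduction of the tert-butyl ester, returns the auxiliary and does not enolise the stereocentre.

Step 4
Reactants: 7 tert-butyl (4R)-4-(hydroxymethyl)-7-methyloct-7-enoate
Product: 8 (5R)-5-(3-methylbut-3-en-1-yl)oxan-2-one
Conditions: p-TsOH·H2O (5 mol %), toluene, 50 °C
Reagents that add atoms: none
Why: Acid-catalysed lactonisation (intramolecular transesterification) of a δ-hydroxy ester should be strongly favoured for the six-membered ring, and a catalytic sulfonic acid in toluene is mild enough to leave the isopropenyl-type alkene in place.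

Step 5
Reactants: 8 (5R)-5-(3-methylbut-3-en-1-yl)oxan-2-one; 9 prenyl bromide (1-bromo-3-methylbut-2-ene)
Product: 10 (5R)-3-(3-methylbut-2-en-1-yl)-5-(3-methylbut-3-en-1-yl)oxan-2-one (both C3 epimers)
Conditions: LiN(iPr)2, THF, −78 °C; then 9, −78 → −30 °C
Reagents that add atoms: prenyl bromide (9), CC(C)=CCBr
Why: Alkylation of the lactone lithium enolate with an allylic bromide is a routine enolate alkylation, and the C3 configuration does not matter because C3 is enolised again in step 11.

Step 6
Reactants: 11 ethyl (S)-3-hydroxybutanoate; 12 iodomethane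
Product: 13 ethyl (2S,3S)-3-hydroxy-2-methylbutanoate
Conditions: LiN(iPr)2 (2.2 equiv), THF, −50 → −20 °C; then MeI, DMPU, −78 → 0 °C
Reagents that add atoms: iodomethane (12), CI
Why: In the Fráter–Seebach alkylation the chelated alkoxide enolate should be methylated anti to the alkoxide, giving the anti (2S,3S) ester that becomes the trans C2/C3 pair of ring B.

Step 7
Reactants: 13 ethyl (2S,3S)-3-hydroxy-2-methylbutanoate; 14 tert-butyl acetate
Product: 15 tert-butyl (4S,5S)-5-hydroxy-4-methyl-3-oxohexanoate
Conditions: 14, LiN(iPr)2 (3.5 equiv each), THF, −78 °C; then 13, −78 → −30 °C; aq. HCl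
Reagents that add atoms: tert-butyl acetate (14), CC(=O)OC(C)(C)C
Why: Crossed Claisen condensation of the hydroxy ester with excess lithium enolate of tert-butyl acetate should give the δ-hydroxy-β-keto ester, the alkoxide and then the product enolate guarding against over-addition and against loss of the α-stereocentre.

Step 8
Reactants: 15 tert-butyl (4S,5S)-5-hydroxy-4-methyl-3-oxohexanoate; 16 N,N-dimethylacetamide dimethyl acetal (1,1-dimethoxy-N,N-dimethylethanamine)
Product: 18 tert-butyl (2S,3S)-2,3,6-trimethyl-4-oxo-3,4-dihydro-2H-pyran-5-carboxylate, via enaminone 17 (not isolated)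
Conditions: 16 (1.5 equiv), toluene, rt → 50 °C
Reagents that add atoms: N,N-dimethylacetamide dimethyl acetal (16), CC(OC)(OC)N(C)C
Why: Knoevenagel-type condensation of the active methylene with the amide acetal gives the enaminone, and oxa-Michael addition–elimination of the δ-hydroxyl (loss of Me2NH) should close ring B as the 6-methyl dihydropyranone (a Maitland–Japp-type annulation), both stereocentres being carried through and the trans arrangement being also the thermodynamic one.

Step 9
Reactants: 18 tert-butyl (2S,3S)-2,3,6-trimethyl-4-oxo-3,4-dihydro-2H-pyran-5-carboxylate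
Product: 19 (2S,3S)-2,3,6-trimethyl-4-oxo-3,4-dihydro-2H-pyran-5-carboxylic acid
Conditions: CF3CO2H, CH2Cl2, 0 °C → rt
Reagents that add atoms: none
Why: Acidolysis of the tert-butyl ester avoids hydroxide, which would add to C6 of the β-alkoxy enone, and the acid should be stable because its α-carbon is sp2 and the usual cyclic decarboxylation is not open to it.

Step 10
Reactants: 19 (2S,3S)-2,3,6-trimethyl-4-oxo-3,4-dihydro-2H-pyran-5-carboxylic acid
Product: 20 (2S,3S)-2,3,6-trimethyl-4-oxo-3,4-dihydro-2H-pyran-5-carbonyl chloride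
Conditions: (COCl)2, DMF (cat.), CH2Cl2, 0 °C → rt; used crude
Reagents that add atoms: oxalyl chloride, O=C(Cl)C(=O)Cl
Why: Acid chloride formation with oxalyl chloride and catalytic DMF (Vilsmeier-type activation) is standard for 4-oxopyran-3-carboxylic acids and touches neither stereocentre.

Step 11
Reactants: 10 (5R)-3-(3-methylbut-2-en-1-yl)-5-(3-methylbut-3-en-1-yl)oxan-2-one; 20 (2S,3S)-2,3,6-trimethyl-4-oxo-3,4-dihydro-2H-pyran-5-carbonyl chloride
Product: 22 (2S,3S,6R)-4-hydroxy-6-[(2R)-2-(hydroxymethyl)-5-methylhex-5-en-1-yl]-2,3-dimethyl-6-(3-methylbut-2-en-1-yl)-2,3-dihydro-5H-chromene-5,7(6H)-dione, via keto lactone 21 (not isolated)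
Conditions: 10, LiN(SiMe3)2 (1.05 equiv), THF, −78 °C; 20 (1.15 equiv), −78 °C; then LiN(SiMe3)2 (2.3 equiv), −78 → 0 °C; aq. HCl to pH 3
Reagents that add atoms: acid chloride 20, O=C(Cl)C1=C(C)O[C@@H](C)[C@H](C)C1=O
Why: The lithium enolate of 10 (planar at C3, so both epimers converge) should be C-acylated by 20 with loss of chloride, as in known acylations of ester and lactone lithium enolates, giving keto lactone 21 with no α-hydrogen left. The second charge of base then removes a proton from the pyranone C6-methyl group, which is vinylogous to both the ring B ketone and the new ketone; this carbon adds to the lactone carbonyl in an intramolecular Dieckmann-type Claisen condensation, and the tetrahedral adduct breaks down with the ring oxygen leaving as a primary alkoxide, which opens the lactone. Ring A closes in the 6-(enolendo)-exo-trig mode, the methyl-derived carbon being the only dienolate terminus that can reach the lactone carbonyl. The quaternary centre (C6 of 22) is set in the acylation: the half-chair enolate carries the C5 side chain pseudo-equatorially and the acid chloride approaches axially on the face of the C5 hydrogen, so the acyl group ends trans and the prenyl group cis to that side chain. The step needs this facial selectivity (secured by the C5 substituent) and C- over O-acylation ahead of proton transfer from the methyl group of 20 (lithium counter-ion, THF, −78 °C, second base charge only after the acylation). The two carbonyls flanking C6 have different origins (lactone and acid chloride) and are never interchangeable, so the configuration is retained, and the trione is at once deprotonated to its delocalised anion, which drives the closure to completion.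

Step 12
Reactants: 22 (2S,3S,6R)-4-hydroxy-6-[(2R)-2-(hydroxymethyl)-5-methylhex-5-en-1-yl]-2,3-dimethyl-6-(3-methylbut-2-en-1-yl)-2,3-dihydro-5H-chromene-5,7(6H)-dione
Product: 23 (2R)-2-{[(2S,3S,6R)-4-hydroxy-2,3-dimethyl-6-(3-methylbut-2-en-1-yl)-5,7-dioxo-3,5,6,7-tetrahydro-2H-chromen-6-yl]methyl}-5-methylhex-5-enal
Conditions: Dess–Martin periodinane (1.2 equiv), CH2Cl2, 0 °C → rt; aq. Na2S2O3 (pH 4); used at once
Reagents that add atoms: none
Why: Dess–Martin oxidation of the primary alcohol is fast under neutral conditions, under which the trione should stay as its chelated enol and the α-stereocentre of the aldehyde should not epimerise.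

Step 13
Reactants: 23 (2R)-2-{[(2S,3S,6R)-4-hydroxy-2,3-dimethyl-6-(3-methylbut-2-en-1-yl)-5,7-dioxo-3,5,6,7-tetrahydro-2H-chromen-6-yl]methyl}-5-methylhex-5-enal; 24 isopropyltriphenylphosphonium iodide
Product: 25 (2S,3S,6S)-4-hydroxy-2,3-dimethyl-6-(3-methylbut-2-en-1-yl)-6-[(2R)-5-methyl-2-(2-methylprop-1-en-1-yl)hex-5-en-1-yl]-2,3-dihydro-5H-chromene-5,7(6H)-dione
Conditions: 24 (4 equiv), n-BuLi (3.8 equiv), THF, 0 °C; then 23, −78 → 0 °C; aq. NH4Cl, then pH 3
Reagents that add atoms: isopropyltriphenylphosphonium iodide (24), CC(C)[P+](c1ccccc1)(c1ccccc1)c1ccccc1.[I-]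
Why: In this Wittig olefination with a non-stabilised ylide the first equivalent turns the acidic enol into its delocalised enolate, which shields the ring carbonyls, and the aldehyde should be olefinated at low temperature faster than it is enolised.

Step 14
Reactants: 25 (2S,3S,6S)-4-hydroxy-2,3-dimethyl-6-(3-methylbut-2-en-1-yl)-6-[(2R)-5-methyl-2-(2-methylprop-1-en-1-yl)hex-5-en-1-yl]-2,3-dihydro-5H-chromene-5,7(6H)-dione; 26 (E)-cinnamaldehyde
Product: 27 enol δ-lactone of the target: a (4R)-4-phenyl-3,4-dihydropyran-2-one ring fused across C7–C8 of 25 (O7–C(=O)–CH2–CH(Ph)–C8), ring B as its C4 ketone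
Conditions: 26 (1.5 equiv), 2-mesityl-5a,10b-dihydro-4H,6H-indeno[2,1-b][1,2,4]triazolo[4,3-d][1,4]oxazin-2-ium chloride (antipode giving R, 10 mol %), 3,3′,5,5′-tetra-tert-butyldiphenoquinone (1.2 equiv), iPr2NEt (1.2 equiv), toluene, rt
Reagents that add atoms: (E)-cinnamaldehyde (26), O=C/C=C/c1ccccc1
Why: In this oxidative carbene-catalysed Michael addition–lactonisation the α,β-unsaturated acyl azolium formed from cinnamaldehyde should be attacked by C8, the only free nucleophilic carbon, and then be released by O7, so the chiral catalyst sets the benzylic (R) centre with little bias expected from the distant C6 centre.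

Step 15
Reactants: 27 enol δ-lactone of the target
Product: 28 (3R)-3-{(2S,3S,6S)-4-hydroxy-2,3-dimethyl-6-(3-methylbut-2-en-1-yl)-6-[(2R)-5-methyl-2-(2-methylprop-1-en-1-yl)hex-5-en-1-yl]-5,7-dioxo-3,5,6,7-tetrahydro-2H-chromen-8-yl}-3-phenylpropanoic acid (CNP0155375.2)
Conditions: LiOH, THF/H2O, 0 °C → rt; then 1 M HCl
Reagents that add atoms: water (delivered as hydroxide), O
Why: Saponification of the enol lactone, an activated ester, should be fast at 0 °C, and the ring A trione is protected as its delocalised anion until acidification, so no stereocentre is at risk.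

**Compound list**

1 | 5-methylhex-5-enoic acid | C=C(C)CCCC(=O)O | starting material
2 | (S)-4-benzyloxazolidin-2-one | O=C1N[C@@H](Cc2ccccc2)CO1 | starting material
3 | 5-methylhex-5-enoic pivalic anhydride (formed in the flask) | C=C(C)CCCC(=O)OC(=O)C(C)(C)C | intermediate
4 | (S)-4-benzyl-3-(5-methylhex-5-enoyl)oxazolidin-2-one | C=C(C)CCCC(=O)N1[C@@H](Cc2ccccc2)COC1=O | intermediate
5 | tert-butyl acrylate | C=CC(=O)OC(C)(C)C | starting material
6 | tert-butyl (4R)-4-{[(4S)-4-benzyl-2-oxooxazolidin-3-yl]carbonyl}-7-methyloct-7-enoate | C=C(C)CC[C@H](CCC(=O)OC(C)(C)C)C(=O)N1[C@@H](Cc2ccccc2)COC1=O | intermediate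
7 | tert-butyl (4R)-4-(hydroxymethyl)-7-methyloct-7-enoate | C=C(C)CC[C@@H](CO)CCC(=O)OC(C)(C)C | intermediate
8 | (5R)-5-(3-methylbut-3-en-1-yl)oxan-2-one | C=C(C)CC[C@@H](CO1)CCC1=O | intermediate
9 | prenyl bromide | CC(C)=CCBr | starting material
10 | (5R)-3-(3-methylbut-2-en-1-yl)-5-(3-methylbut-3-en-1-yl)oxan-2-one, both C3 epimers | C=C(C)CC[C@@H](CO1)CC(CC=C(C)C)C1=O | intermediate
11 | ethyl (S)-3-hydroxybutanoate | CCOC(=O)C[C@H](C)O | starting material
12 | iodomethane | CI | starting material
13 | ethyl (2S,3S)-3-hydroxy-2-methylbutanoate | CCOC(=O)[C@@H](C)[C@H](C)O | intermediate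
14 | tert-butyl acetate | CC(=O)OC(C)(C)C | starting material
15 | tert-butyl (4S,5S)-5-hydroxy-4-methyl-3-oxohexanoate | CC(C)(C)OC(=O)CC(=O)[C@@H](C)[C@H](C)O | intermediate
16 | N,N-dimethylacetamide dimethyl acetal | CC(OC)(OC)N(C)C | starting material
17 | tert-butyl (4S,5S)-2-[1-(dimethylamino)ethylidene]-5-hydroxy-4-methyl-3-oxohexanoate (enaminone, formed in the flask) | CC(C)(C)OC(=O)C(=C(C)N(C)C)C(=O)[C@@H](C)[C@H](C)O | intermediate
18 | tert-butyl (2S,3S)-2,3,6-trimethyl-4-oxo-3,4-dihydro-2H-pyran-5-carboxylate | CC(C)(C)OC(=O)C1=C(C)O[C@@H](C)[C@H](C)C1=O | intermediate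
19 | (2S,3S)-2,3,6-trimethyl-4-oxo-3,4-dihydro-2H-pyran-5-carboxylic acid | OC(=O)C1=C(C)O[C@@H](C)[C@H](C)C1=O | intermediate
20 | (2S,3S)-2,3,6-trimethyl-4-oxo-3,4-dihydro-2H-pyran-5-carbonyl chloride | O=C(Cl)C1=C(C)O[C@@H](C)[C@H](C)C1=O | intermediate
21 | (3S,5R)-3-(3-methylbut-2-en-1-yl)-5-(3-methylbut-3-en-1-yl)-3-[(2S,3S)-2,3,6-trimethyl-4-oxo-3,4-dihydro-2H-pyran-5-carbonyl]oxan-2-one (keto lactone, formed in the flask) | C=C(C)CC[C@@H](CO1)C[C@](CC=C(C)C)(C1=O)C(=O)C2=C(C)O[C@@H](C)[C@H](C)C2=O | intermediate
22 | (2S,3S,6R)-4-hydroxy-6-[(2R)-2-(hydroxymethyl)-5-methylhex-5-en-1-yl]-2,3-dimethyl-6-(3-methylbut-2-en-1-yl)-2,3-dihydro-5H-chromene-5,7(6H)-dione | C=C(C)CC[C@@H](CO)C[C@@]1(CC=C(C)C)C(=O)C2=C(O)[C@@H](C)[C@H](C)OC2=CC1=O | intermediate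
23 | (2R)-2-{[(2S,3S,6R)-4-hydroxy-2,3-dimethyl-6-(3-methylbut-2-en-1-yl)-5,7-dioxo-3,5,6,7-tetrahydro-2H-chromen-6-yl]methyl}-5-methylhex-5-enal | C=C(C)CC[C@@H](C=O)C[C@@]1(CC=C(C)C)C(=O)C2=C(O)[C@@H](C)[C@H](C)OC2=CC1=O | intermediate
24 | isopropyltriphenylphosphonium iodide | CC(C)[P+](c1ccccc1)(c1ccccc1)c1ccccc1.[I-] | starting material
25 | (2S,3S,6S)-4-hydroxy-2,3-dimethyl-6-(3-methylbut-2-en-1-yl)-6-[(2R)-5-methyl-2-(2-methylprop-1-en-1-yl)hex-5-en-1-yl]-2,3-dihydro-5H-chromene-5,7(6H)-dione | C=C(C)CC[C@@H](C=C(C)C)C[C@@]1(CC=C(C)C)C(=O)C2=C(O)[C@@H](C)[C@H](C)OC2=CC1=O | intermediate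
26 | (E)-cinnamaldehyde | O=C/C=C/c1ccccc1 | starting material
27 | enol δ-lactone of the target ((4R)-4-phenyl-3,4-dihydropyran-2-one fused across C7–C8 of 25, C4 ketone form) | C=C(C)CC[C@@H](C=C(C)C)C[C@@]1(CC=C(C)C)C(=O)C2=C(O[C@@H](C)[C@H](C)C2=O)C2=C1OC(=O)C[C@@H]2c1ccccc1 | intermediate
28 | (3R)-3-{(2S,3S,6S)-4-hydroxy-2,3-dimethyl-6-(3-methylbut-2-en-1-yl)-6-[(2R)-5-methyl-2-(2-methylprop-1-en-1-yl)hex-5-en-1-yl]-5,7-dioxo-3,5,6,7-tetrahydro-2H-chromen-8-yl}-3-phenylpropanoic acid | C=C(C)CC[C@@H](C=C(C)C)C[C@@]1(CC=C(C)C)C(=O)C2=C(O)[C@@H](C)[C@H](C)OC2=C([C@H](CC(=O)O)c2ccccc2)C1=O | target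

**Step count and weak points**

Total steps: 15. Longest linear sequence: 10 steps (steps 1–5 then 11–15; the ring B branch, steps 6–10 then 11–15, is equally long).

Steps most likely to fail:

1. Step 11. Proton transfer from the acidic C6-methyl group of 20 to the hindered tetrasubstituted lactone enolate, or O-acylation of that enolate, may outrun C–C bond formation, so that the second charge of base meets unacylated material. The fallback separates the two events and forms the C–C bond without a basic enolate. It sets out from 10: LiN(iPr)2 and Me3SiCl (THF, −78 °C) should give the trimethylsilyl ketene acetal F1. F1 is acylated at carbon by 20 under ZnCl2 catalysis in CH2Cl2 (Mukaiyama-type acylation of a silyl ketene acetal by an acid chloride, with the same axial approach and hence the same face). This gives keto lactone 21, now isolated, which is closed with LiN(SiMe3)2 (2.2 equiv, THF, −78 → 0 °C), and the route is rejoined at 22.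

2. Step 14. Facial control by the carbene catalyst may be eroded by the resident C6 centre, or slow lactonisation onto the hindered O7 may stall catalyst turnover. The fallback sets out from 25: Michael addition to commercial 5-benzylidene-2,2-dimethyl-1,3-dioxane-4,6-dione under a bifunctional cinchona squaramide (tertiary amine plus hydrogen-bond donor) in CH2Cl2 should give the Meldrum's acid Michael adduct F2. The C-benzylic epimers are diastereomers and can be separated at this stage if control is incomplete. Warming F2 in toluene (80 °C) expels acetone and CO2 through the acylketene and closes the same enol lactone, so the route is rejoined at 27.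

3. Step 12. The pentavalent iodine oxidant may attack the electron-rich enol carbon C8 of ring A instead of, or after, oxidising the alcohol, and the free acidic enol may afterwards cause aldol-type self-reaction of 23 or consume ylide in step 13. The fallback masks the enol first and sets out from 22: Me3SiCHN2 (toluene/MeOH, 0 °C) should methylate only the acidic enol oxygen, giving the methyl enol ether F3 (drawn as the C4 ether; a regioisomeric ether would serve equally). Dess–Martin oxidation then gives the aldehyde F4, and Wittig olefination with the ylide from 24 gives the alkene F5, both on a neutral substrate. LiCl in DMSO (100 °C, nucleophilic demethylation of the vinylogous ester) returns the route to 25.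

**Further compounds**

F1 | step 11 | trimethyl{[(3R)-5-(3-methylbut-2-en-1-yl)-3-(3-methylbut-3-en-1-yl)-3,4-dihydro-2H-pyran-6-yl]oxy}silane | C=C(C)CC[C@H]1COC(O[Si](C)(C)C)=C(CC=C(C)C)C1
F2 | step 14 | 5-{(R)-[(2S,3S,6S)-4-hydroxy-2,3-dimethyl-6-(3-methylbut-2-en-1-yl)-6-[(2R)-5-methyl-2-(2-methylprop-1-en-1-yl)hex-5-en-1-yl]-5,7-dioxo-3,5,6,7-tetrahydro-2H-chromen-8-yl](phenyl)methyl}-2,2-dimethyl-1,3-dioxane-4,6-dione | C=C(C)CC[C@@H](C=C(C)C)C[C@@]1(CC=C(C)C)C(=O)C2=C(O)[C@@H](C)[C@H](C)OC2=C([C@H](C2C(=O)OC(C)(C)OC2=O)c2ccccc2)C1=O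
F3 | step 12 | (2S,3S,6R)-6-[(2R)-2-(hydroxymethyl)-5-methylhex-5-en-1-yl]-4-methoxy-2,3-dimethyl-6-(3-methylbut-2-en-1-yl)-2,3-dihydro-5H-chromene-5,7(6H)-dione | C=C(C)CC[C@@H](CO)C[C@@]1(CC=C(C)C)C(=O)C2=C(OC)[C@@H](C)[C@H](C)OC2=CC1=O
F4 | step 12 | (2R)-2-{[(2S,3S,6R)-4-methoxy-2,3-dimethyl-6-(3-methylbut-2-en-1-yl)-5,7-dioxo-3,5,6,7-tetrahydro-2H-chromen-6-yl]methyl}-5-methylhex-5-enal | C=C(C)CC[C@@H](C=O)C[C@@]1(CC=C(C)C)C(=O)C2=C(OC)[C@@H](C)[C@H](C)OC2=CC1=O
F5 | step 12 | (2S,3S,6S)-4-methoxy-2,3-dimethyl-6-(3-methylbut-2-en-1-yl)-6-[(2R)-5-methyl-2-(2-methylprop-1-en-1-yl)hex-5-en-1-yl]-2,3-dihydro-5H-chromene-5,7(6H)-dione | C=C(C)CC[C@@H](C=C(C)C)C[C@@]1(CC=C(C)C)C(=O)C2=C(OC)[C@@H](C)[C@H](C)OC2=CC1=O
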